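The route rests on cutting the C2–C3 bond of pyranone ring C. C2 is read as a former methoxy carbon and C3 as a carbene carbon. The precursor is therefore an open α-aryl-α-diazoketone: the finished chromene (rings B and D) sits on the diazo carbon, and ring A is a 2,6-dimethoxy-4-(methoxymethoxy)benzoyl group. A chiral dirhodium carboxylate expels N2 and the carbene inserts into a methoxy C–H bond. This closes ring C (O1, C2, C3, C4, C4a, C8a) and sets C3 in one neutral operation. The step exploits the O1–C2H2 unit next to C3 and the local symmetry of phloroglucinol ring A. Both ortho OMe groups are equivalent, and the survivor becomes the chelated, easily cleaved 5-OMe.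

Key step: step 7

Numbering used: isoflavanone numbering (O1, C2, C3, C4, C4a, C5 to C8, C8a in rings C and A; C1' to C6' in ring B). Ring D is the dimethylpyran fused to ring B. The target is the 3R enantiomer.
Assumption 1: 1-(4-hydroxy-2,6-dimethoxyphenyl)ethan-1-one is treated as a purchasable building block.
Assumption 2: the sense of induction of the dirhodium catalyst on this substrate cannot be derived safely from a model. The route is written with the S-configured ligand as giving 3R. If a test run shows 3S, the equally available Rh2(R-PTAD)4 is used and nothing else changes.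

Step 1
Reactants: 1 4-bromoresorcinol (4-bromobenzene-1,3-diol)
Product: 2 2-bromo-5-(methoxymethoxy)phenol
Conditions: MOMCl (1.0 equiv), i-Pr2NEt (1.1 equiv), CH2Cl2, 0 °C to rt
Reagents that add atoms: chloromethyl methyl ether (MOMCl), COCCl
Why: Base-mediated O-alkylation (Williamson type) with one equivalent of MOMCl should go to the hydroxyl para to bromine, since the other hydroxyl is flanked by and hydrogen-bonded to bromine and gives the less nucleophilic phenoxide, and the minor isomer and the bis-ether are removed by chromatography.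

Step 2
Reactants: 2 2-bromo-5-(methoxymethoxy)phenol; 3 3-chloro-3-methylbut-1-yne
Product: 4 1-bromo-4-(methoxymethoxy)-2-[(2-methylbut-3-yn-2-yl)oxy]benzene
Conditions: DBU (1.4 equiv), CuCl2·2H2O (cat.), MeCN, 0 °C
Reagents that add atoms: none
Why: Copper-catalysed propargylic substitution, in which the copper acetylide of 3 ionises easily at the tertiary carbon and the phenoxide of 2 captures it at oxygen at 0 °C, conditions under which the aryl bromide and the MOM ether are inert.

Step 3
Reactants: 4 1-bromo-4-(methoxymethoxy)-2-[(2-methylbut-3-yn-2-yl)oxy]benzene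
Product: 7 8-bromo-5-(methoxymethoxy)-2,2-dimethyl-2H-chromene, via allenylphenol 5 (not isolated), via quinone methide 6 (not isolated)
Conditions: PhNEt2, 180 °C
Reagents that add atoms: none
Why: The aromatic propargyl Claisen rearrangement can only reach the single free ortho carbon (between the two oxygens), and tautomerisation to 5, 1,5-hydrogen shift to 6 and 6π-oxa-electrocyclisation then give ring D with bromine next to the ring oxygen.

Step 4
Reactants: 8 1-(4-hydroxy-2,6-dimethoxyphenyl)ethan-1-one
Product: 9 1-[2,6-dimethoxy-4-(methoxymethoxy)phenyl]ethan-1-one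
Conditions: MOMCl (1.2 equiv), i-Pr2NEt (1.5 equiv), CH2Cl2, 0 °C to rt
Reagents that add atoms: chloromethyl methyl ether (MOMCl), COCCl
Why: Williamson-type O-alkylation of the only free phenol masks it against the bases of the next two steps and places no reactive C–H bond within reach of the later carbene.

Step 5
Reactants: 7 8-bromo-5-(methoxymethoxy)-2,2-dimethyl-2H-chromene; 9 1-[2,6-dimethoxy-4-(methoxymethoxy)phenyl]ethan-1-one
Product: 10 1-[2,6-dimethoxy-4-(methoxymethoxy)phenyl]-2-[5-(methoxymethoxy)-2,2-dimethyl-2H-chromen-8-yl]ethan-1-one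
Conditions: Pd(OAc)2 (2 mol %), XPhos (4 mol %), NaOt-Bu (2.2 equiv), toluene, 80 °C
Reagents that add atoms: none
Why: Palladium-catalysed ketone α-arylation (Buchwald–Hartwig type), in which zerovalent palladium inserts into the C–Br bond, the methyl ketone enolate binds and reductive elimination forms the C3–C1' bond, while the bulky ligand, the ortho oxygen of 7 and deprotonation of 10 by the excess base stop a second arylation.

Step 6
Reactants: 10 1-[2,6-dimethoxy-4-(methoxymethoxy)phenyl]-2-[5-(methoxymethoxy)-2,2-dimethyl-2H-chromen-8-yl]ethan-1-one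
Product: 11 2-diazo-1-[2,6-dimethoxy-4-(methoxymethoxy)phenyl]-2-[5-(methoxymethoxy)-2,2-dimethyl-2H-chromen-8-yl]ethan-1-one
Conditions: p-ABSA (1.3 equiv), DBU (1.5 equiv), MeCN, 0 °C to rt, dark
Reagents that add atoms: 4-acetamidobenzenesulfonyl azide (p-ABSA), CC(=O)Nc1ccc(cc1)S(=O)(=O)N=[N+]=[N-]
Why: Regitz diazo transfer, in which DBU deprotonates the doubly activated benzylic methylene of the deoxybenzoin, the enolate attacks the terminal nitrogen of the sulfonyl azide and the adduct collapses to diazoketone and sulfonamide, all ethers and the chromene being inert to the amidine base.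

Step 7
Reactants: 11 2-diazo-1-[2,6-dimethoxy-4-(methoxymethoxy)phenyl]-2-[5-(methoxymethoxy)-2,2-dimethyl-2H-chromen-8-yl]ethan-1-one
Product: 13 (3R)-5-methoxy-7-(methoxymethoxy)-3-[5-(methoxymethoxy)-2,2-dimethyl-2H-chromen-8-yl]-2,3-dihydro-4H-chromen-4-one, via rhodium carbene 12 (not isolated)
Conditions: Rh2(S-PTAD)4 (1 mol %), 4 Å MS, dry degassed CH2Cl2, slow addition of 11 (final 0.01 M), 0 °C to rt
Reagents that add atoms: none
Why: Loss of N2 at the dirhodium core gives donor/acceptor carbene 12, whose electrophilic carbon takes a methoxy C–H bond in a concerted, asynchronous three-centre insertion in which the hydride-like shift is supported by the lone pair of the ether oxygen, so that H ends on C3 and the C2–C3 bond forms. The closest known reaction types are the dirhodium-catalysed intramolecular C–H insertion of o-alkoxyaryl α-diazoketones next to the ether oxygen, which gives chroman-4-ones, the C–H insertions of α-aryl-α-diazoketones, and the insertion of donor/acceptor carbenes into methyl ethers. Ring C closes in the 1,6-insertion mode (carbene carbon, C4, C4a, C8a, O1, methyl carbon), the usual five-membered mode being impossible because position 5 is the oxygen atom itself. C3 is the former carbene carbon and its configuration is fixed by the carbene face that the chiral phthalimido carboxylate pocket of the catalyst leaves open, and the neutral, base-free medium keeps the acidic C3–H centre intact. Site selectivity is secured by the substrate: the two ortho OMe groups are interchanged by rotation about the C4–C4a bond and give the same product, the gem-dimethyl C–H bonds are unactivated and held away by ring D, the MOM groups and the hindered chromene alkene cannot reach the carbene within the molecule, and slow addition at high dilution suppresses intermolecular cyclopropanation and carbene dimerisation. Attack of the methoxy oxygen on the carbene gives a five-membered oxonium ylide reversibly, but methyl is a poor migrating group, so this path should drain back to insertion.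

Step 8
Reactants: 13 (3R)-5-methoxy-7-(methoxymethoxy)-3-[5-(methoxymethoxy)-2,2-dimethyl-2H-chromen-8-yl]-2,3-dihydro-4H-chromen-4-one
Product: 14 (3R)-5,7-dihydroxy-3-(5-hydroxy-2,2-dimethyl-2H-chromen-8-yl)-2,3-dihydro-4H-chromen-4-one
Conditions: BCl3 (1 M in CH2Cl2, 5 equiv), CH2Cl2, −78 to 0 °C; then pH 7 phosphate buffer, 0 °C
Reagents that add atoms: none
Why: Lewis acid ether cleavage, in which BCl3 chelates C4=O and the peri 5-OMe so that chloride removes that methyl group, the two MOM acetals are opened by the same reagent, and the low temperature and absence of base should leave C3 and the chromene double bond untouched before hydrolytic work-up frees the three phenols.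

Compound list
1 | 4-bromoresorcinol | Oc1ccc(Br)c(O)c1 | starting material
2 | 2-bromo-5-(methoxymethoxy)phenol | COCOc1ccc(Br)c(O)c1 | intermediate
3 | 3-chloro-3-methylbut-1-yne | CC(C)(Cl)C#C | starting material
4 | 1-bromo-4-(methoxymethoxy)-2-[(2-methylbut-3-yn-2-yl)oxy]benzene | COCOc1ccc(Br)c(OC(C)(C)C#C)c1 | intermediate
5 | 6-bromo-3-(methoxymethoxy)-2-(3-methylbuta-1,2-dien-1-yl)phenol (allenylphenol, not isolated) | COCOc1ccc(Br)c(O)c1C=C=C(C)C | intermediate
6 | 2-bromo-5-(methoxymethoxy)-6-(3-methylbut-2-en-1-ylidene)cyclohexa-2,4-dien-1-one (quinone methide, not isolated) | O=C1C(Br)=CC=C(OCOC)C1=CC=C(C)C | intermediate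
7 | 8-bromo-5-(methoxymethoxy)-2,2-dimethyl-2H-chromene | CC1(C)C=Cc2c(OCOC)ccc(Br)c2O1 | intermediate
8 | 1-(4-hydroxy-2,6-dimethoxyphenyl)ethan-1-one | CC(=O)c1c(OC)cc(O)cc1OC | starting material
9 | 1-[2,6-dimethoxy-4-(methoxymethoxy)phenyl]ethan-1-one | CC(=O)c1c(OC)cc(OCOC)cc1OC | intermediate
10 | 1-[2,6-dimethoxy-4-(methoxymethoxy)phenyl]-2-[5-(methoxymethoxy)-2,2-dimethyl-2H-chromen-8-yl]ethan-1-one | CC1(C)C=Cc2c(OCOC)ccc(CC(=O)c3c(OC)cc(OCOC)cc3OC)c2O1 | intermediate
11 | 2-diazo-1-[2,6-dimethoxy-4-(methoxymethoxy)phenyl]-2-[5-(methoxymethoxy)-2,2-dimethyl-2H-chromen-8-yl]ethan-1-one | CC1(C)C=Cc2c(OCOC)ccc(C(=[N+]=[N-])C(=O)c3c(OC)cc(OCOC)cc3OC)c2O1 | intermediate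
12 | rhodium carbene of 11 (dirhodium tetracarboxylate core drawn as one Rh atom, not isolated) | CC1(C)C=Cc2c(OCOC)ccc(C(=[Rh])C(=O)c3c(OC)cc(OCOC)cc3OC)c2O1 | intermediate
13 | (3R)-5-methoxy-7-(methoxymethoxy)-3-[5-(methoxymethoxy)-2,2-dimethyl-2H-chromen-8-yl]-2,3-dihydro-4H-chromen-4-one | CC1(C)C=Cc2c(OCOC)ccc([C@@H]3COc4cc(OCOC)cc(OC)c4C3=O)c2O1 | intermediate
14 | (3R)-5,7-dihydroxy-3-(5-hydroxy-2,2-dimethyl-2H-chromen-8-yl)-2,3-dihydro-4H-chromen-4-one | CC1(C)C=Cc2c(O)ccc([C@@H]3COc4cc(O)cc(O)c4C3=O)c2O1 | target

Total step count: 8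
Longest linear sequence: 7 steps (steps 1, 2, 3, 5, 6, 7, 8)

Steps most likely to fail

Step 7. Several things may go wrong:
- The methoxy oxygen may capture the carbene, followed by shift or loss of the methyl group, which contracts the ring.
- The electron-rich aryl group may migrate in a Wolff-type process.
- After a stepwise hydride shift, O-alkylation may occur instead of C-alkylation.
- Facial selectivity may be poor.

The fallback sets out from 10 and comes back at 13, and ring C stays the last ring closed. Chelation-controlled removal of one ortho methyl group with MgI2·OEt2 (toluene/Et2O, 80 °C) should give 1-[2-hydroxy-6-methoxy-4-(methoxymethoxy)phenyl]-2-[5-(methoxymethoxy)-2,2-dimethyl-2H-chromen-8-yl]ethan-1-one F1. Paraformaldehyde and Et2NH in EtOH at reflux (Mannich methylenation) should give the α-methylene ketone F2. This closes on the spot by 6-endo-trig oxa-Michael addition to the racemic isoflavanone F3. Asymmetric transfer hydrogenation with dynamic kinetic resolution follows (RuCl[(R,R)-TsDPEN](p-cymene), HCO2H/Et3N, EtOAc, 40 °C). C3 epimerises in the amine buffer during this reduction, which should give the cis-(3R,4R)-isoflavan-4-ol F4. Dess–Martin periodinane (CH2Cl2, 0 °C) then oxidises C4 back to the ketone 13 without base.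

Step 8. The boron-chelated ketone may enolise and lose configurational purity at C3. HCl may add to the chromene double bond. MOM-derived cations may attack the electron-rich rings in a Friedel–Crafts manner. The fallback sets out from 13 and comes back at 14. It separates the two kinds of ether cleavage into two orthogonal operations with other mechanisms. MgI2·OEt2 (toluene/Et2O, 60 °C) removes only the chelated methyl group by iodide attack, giving (3R)-5-hydroxy-7-(methoxymethoxy)-3-[5-(methoxymethoxy)-2,2-dimethyl-2H-chromen-8-yl]-2,3-dihydro-4H-chromen-4-one F5. Brønsted acid acetal exchange (dilute HCl in MeOH, 40 °C) then removes both MOM groups to give 14.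

Step 5. Oxidative addition into the electron-rich bromide may be slow and the catalyst may decay. The enolate may undergo aldol self-condensation, or a second arylation may occur. The fallback sets out from 9 and 7 and comes back at 11, so it replaces steps 5 and 6. Ketone 9 is trifluoroacetylated (LiHMDS, CF3CO2CH2CF3, THF, −78 °C) to 4,4,4-trifluoro-1-[2,6-dimethoxy-4-(methoxymethoxy)phenyl]butane-1,3-dione F6. Without isolation, F6 undergoes detrifluoroacetylative diazo transfer (MsN3, Et3N, MeCN, rt) to 2-diazo-1-[2,6-dimethoxy-4-(methoxymethoxy)phenyl]ethan-1-one F7. Bromide 7 is converted by copper-catalysed aromatic halogen exchange (CuI, NaI, N,N'-dimethylethylenediamine, dioxane, 110 °C) into 8-iodo-5-(methoxymethoxy)-2,2-dimethyl-2H-chromene F8. Palladium-catalysed C–H arylation of the acyldiazomethane (Pd(PPh3)4, Ag2CO3, Et3N, toluene, rt) then joins F7 and F8 directly to 11.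

Further compounds
F1 | step 7 | 1-[2-hydroxy-6-methoxy-4-(methoxymethoxy)phenyl]-2-[5-(methoxymethoxy)-2,2-dimethyl-2H-chromen-8-yl]ethan-1-one | CC1(C)C=Cc2c(OCOC)ccc(CC(=O)c3c(O)cc(OCOC)cc3OC)c2O1
F2 | step 7 | 1-[2-hydroxy-6-methoxy-4-(methoxymethoxy)phenyl]-2-[5-(methoxymethoxy)-2,2-dimethyl-2H-chromen-8-yl]prop-2-en-1-one | CC1(C)C=Cc2c(OCOC)ccc(C(=C)C(=O)c3c(O)cc(OCOC)cc3OC)c2O1
F3 | step 7 | racemic 5-methoxy-7-(methoxymethoxy)-3-[5-(methoxymethoxy)-2,2-dimethyl-2H-chromen-8-yl]-2,3-dihydro-4H-chromen-4-one | CC1(C)C=Cc2c(OCOC)ccc(C3COc4cc(OCOC)cc(OC)c4C3=O)c2O1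
F4 | step 7 | (3R,4R)-5-methoxy-7-(methoxymethoxy)-3-[5-(methoxymethoxy)-2,2-dimethyl-2H-chromen-8-yl]-3,4-dihydro-2H-chromen-4-ol | CC1(C)C=Cc2c(OCOC)ccc([C@@H]3COc4cc(OCOC)cc(OC)c4[C@@H]3O)c2O1
F5 | step 8 | (3R)-5-hydroxy-7-(methoxymethoxy)-3-[5-(methoxymethoxy)-2,2-dimethyl-2H-chromen-8-yl]-2,3-dihydro-4H-chromen-4-one | CC1(C)C=Cc2c(OCOC)ccc([C@@H]3COc4cc(OCOC)cc(O)c4C3=O)c2O1
F6 | step 5 | 4,4,4-trifluoro-1-[2,6-dimethoxy-4-(methoxymethoxy)phenyl]butane-1,3-dione | COCOc1cc(OC)c(C(=O)CC(=O)C(F)(F)F)c(OC)c1
F7 | step 5 | 2-diazo-1-[2,6-dimethoxy-4-(methoxymethoxy)phenyl]ethan-1-one | COCOc1cc(OC)c(C(=O)C=[N+]=[N-])c(OC)c1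
F8 | step 5 | 8-iodo-5-(methoxymethoxy)-2,2-dimethyl-2H-chromene | CC1(C)C=Cc2c(OCOC)ccc(I)c2O1
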